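**Plan**
1. Retrosynthetic cuts: the ester C(=O)–O bond; the C3–C4 and C5–C6 bonds of the cyclohexene ring (C1 = carbinol carbon, C3=C4 = alkene, C4 bears CH3); the two aryl–CH2 (prenyl) bonds.
2. Enabling feature: C1 of the cyclohexene carries O, isopropyl and two ring CH2 arms (C2, C6) that differ only in where the C3=C4 double bond lies. C1 therefore maps onto C3 of an achiral 3-isopropyl-3-siloxycyclobutanone whose two C(=O)–CH2 bonds are enantiotopic.
3. Forward: the cyclobutanone is made from 3-(benzyloxy)cyclobutanone. Nickel-catalysed enantioselective insertion of a silyl-capped propyne into one C(=O)–CH2 bond expands the four-membered ring to the six-membered ring (the only ring-forming event) and gives a 2-methylcyclohex-2-enone.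
4. C-desilylation, reductive 1,3-transposition of the enone tosylhydrazone (carbonyl carbon becomes C3–H, double bond lands at C3=C4) and O-desilylation give (R)-terpinen-4-ol.
5. The acid comes from methyl 3,5-dibromo-4-hydroxybenzoate by O-methylation, twofold Stille prenylation and saponification; the lithium alkoxide of the alcohol is acylated with the acid chloride last.
6. Stereochemistry: the single stereocentre is set in the key step by the chiral ligand on nickel (desymmetrisation). The later alkene placement is a concerted, regiospecific retro-ene step, so the alkene position on which the configuration rests is not scrambled.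

Key step: step 6

Remark: the sense of induction of the chiral nickel catalyst cannot be predicted with confidence, so the ligand antipode is assumed to be fixed by screening, with the (R) assignment checked at the free terpinen-4-ol stage by optical rotation and chiral GC.

**Step 1**
Reactants: 1 3-(benzyloxy)cyclobutan-1-one
Product: 2 3-(benzyloxy)-1-(propan-2-yl)cyclobutan-1-ol (cis/trans mixture)
Conditions: iPrMgCl, LaCl3·2LiCl (30 mol%), THF, 0 °C; aq NH4Cl
Reagents that add atoms: isopropylmagnesium chloride, CC(C)[Mg]Cl
Why: Lanthanum-promoted Grignard 1,2-addition should outrun enolisation and β-hydride reduction of the strained ketone; both ring diastereomers are carried on because the benzyloxy-bearing carbon becomes a carbonyl in step 4.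

**Step 2**
Reactants: 2 3-(benzyloxy)-1-(propan-2-yl)cyclobutan-1-ol
Product: 3 {[3-(benzyloxy)-1-(propan-2-yl)cyclobutyl]oxy}triethylsilane (cis/trans mixture)
Conditions: TESOTf, 2,6-lutidine, CH2Cl2, −78 °C to 0 °C
Reagents that add atoms: triethylsilyl trifluoromethanesulfonate, CC[Si](CC)(CC)OS(=O)(=O)C(F)(F)F
Why: A silyl triflate with a hindered pyridine base silylates tertiary alcohols without ionising the cyclobutanol (silyl ether formation).

**Step 3**
Reactants: 3 {[3-(benzyloxy)-1-(propan-2-yl)cyclobutyl]oxy}triethylsilane
Product: 4 3-(propan-2-yl)-3-[(triethylsilyl)oxy]cyclobutan-1-ol (cis/trans mixture)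
Conditions: H2 (1 atm), 10% Pd/C, EtOAc, rt
Reagents that add atoms: none
Why: Hydrogenolysis of the benzyl ether in a non-protic solvent should leave the triethylsilyl ether untouched.

**Step 4**
Reactants: 4 3-(propan-2-yl)-3-[(triethylsilyl)oxy]cyclobutan-1-ol
Product: 5 3-(propan-2-yl)-3-[(triethylsilyl)oxy]cyclobutan-1-one
Conditions: Dess–Martin periodinane, NaHCO3, CH2Cl2, 0 °C to rt
Reagents that add atoms: none
Why: Dess–Martin oxidation is mild and buffered, so the β-siloxy cyclobutanone should form without β-elimination or ring opening.

**Step 5**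
Reactants: 6 prop-1-yn-1-ylmagnesium bromide
Product: 7 triethoxy(prop-1-yn-1-yl)silane
Conditions: ClSi(OEt)3, THF, −78 °C to rt; distillation
Reagents that add atoms: chlorotriethoxysilane, CCO[Si](Cl)(OCC)OCC
Why: Nucleophilic substitution at silicon by the alkynyl Grignard reagent displaces chloride much faster than ethoxide, giving the mono-alkynylsilane.

**Step 6**
Reactants: 5 3-(propan-2-yl)-3-[(triethylsilyl)oxy]cyclobutan-1-one and 7 triethoxy(prop-1-yn-1-yl)silane
Product: 8 (5S)-2-methyl-5-(propan-2-yl)-3-(triethoxysilyl)-5-[(triethylsilyl)oxy]cyclohex-2-en-1-one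
Conditions: Ni(cod)2 (10 mol%), BINOL-derived phosphoramidite of bis(1-phenylethyl)amine (20 mol%; all-like diastereomer, of the handedness that delivers 8), toluene, 90 °C
Reagents that add atoms: none
Why: Proposed new method: zerovalent nickel couples the strained C=O of 5 and the alkyne of 7 by oxidative cyclisation to a spiro oxanickelacyclopentene, β-carbon elimination then cleaves one of the two enantiotopic C(=O)–CH2 bonds of the four-membered ring with release of strain to give a seven-membered alkenyl–alkyl nickelacycle, and C(sp2)–C(sp3) reductive elimination closes the cyclohexenone, so the carbonyl carbon–alkyne carbon bond and the alkyne carbon–CH2 bond are made in one operation. The closest known reaction type is the racemic nickel/trialkylphosphine-catalysed intermolecular insertion of internal alkynes into 3,3-disubstituted cyclobutanones, together with the enantioselective intramolecular olefin insertion into cyclobutanones under nickel/chiral phosphoramidite catalysis; the enantioselective intermolecular version with a silylalkyne is the new element. The six-membered ring is closed by a formal [4+2] annulation, that is a two-carbon ring expansion of the cyclobutanone ending in reductive elimination from the seven-membered metallacycle. The only stereocentre, C5, is a pre-existing quaternary carbon that becomes stereogenic when the chiral ligand on nickel selects which enantiotopic ring bond undergoes β-carbon elimination. The step needs alkyne regioselectivity (methyl-bearing carbon to the carbonyl carbon, silicon-bearing carbon to the CH2), which the silyl group should secure because nickel prefers to bind the α-silyl carbon and C–C bond formation occurs at the distal carbon; it also needs chemoselectivity against alkyne oligomerisation and against β-hydride or β-siloxide loss from the alkylnickel intermediate, which the internal silylalkyne, the quaternary C3 of 5 and the poor leaving ability of the bulky siloxide should secure.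

**Step 7**
Reactants: 8 (5S)-2-methyl-5-(propan-2-yl)-3-(triethoxysilyl)-5-[(triethylsilyl)oxy]cyclohex-2-en-1-one
Product: 9 (5R)-2-methyl-5-(propan-2-yl)-5-[(triethylsilyl)oxy]cyclohex-2-en-1-one
Conditions: AgF, THF/MeOH/H2O, rt, dark
Reagents that add atoms: none
Why: Fluoride-assisted silicon-to-silver exchange of the alkenyl trialkoxysilane and protonolysis (protodesilylation) run under near-neutral conditions, so the β-siloxy ketone should not enolise; the stereocentre is untouched and its descriptor changes only because silicon leaves the priority ranking.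

**Step 8**
Reactants: 9 (5R)-2-methyl-5-(propan-2-yl)-5-[(triethylsilyl)oxy]cyclohex-2-en-1-one
Product: 11 triethyl{[(1R)-4-methyl-1-(propan-2-yl)cyclohex-3-en-1-yl]oxy}silane, via tosylhydrazone 10 (not isolated)
Conditions: TsNHNH2, EtOH, 40 °C; then catecholborane, CHCl3, 0 °C to rt; then NaOAc·3H2O, reflux
Reagents that add atoms: none
Why: Condensation to the tosylhydrazone, 1,2-hydride delivery from catecholborane and loss of sulfinate give an allylic diazene that expels N2 by a concerted retro-ene shift, placing hydrogen on the former β-carbon and the double bond at the former carbonyl carbon regiospecifically (reductive 1,3-transposition of an enone, a Wolff–Kishner-type reduction).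

**Step 9**
Reactants: 11 triethyl{[(1R)-4-methyl-1-(propan-2-yl)cyclohex-3-en-1-yl]oxy}silane
Product: 12 (1R)-4-methyl-1-(propan-2-yl)cyclohex-3-en-1-ol
Conditions: Bu4NF, THF, rt to 40 °C
Reagents that add atoms: none
Why: Fluoride cleaves the Si–O bond under non-acidic conditions, which avoids acid-induced cyclisation of the hydroxy alkene to 1,4-cineole.

**Step 10**
Reactants: 13 methyl 3,5-dibromo-4-hydroxybenzoate
Product: 14 methyl 3,5-dibromo-4-methoxybenzoate
Conditions: MeI, K2CO3, acetone, reflux
Reagents that add atoms: iodomethane, CI
Why: Williamson ether synthesis on the acidic, doubly ortho-brominated phenol.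

**Step 11**
Reactants: 14 methyl 3,5-dibromo-4-methoxybenzoate
Product: 15 methyl 4-methoxy-3,5-bis(3-methylbut-2-en-1-yl)benzoate
Conditions: tributyl(3-methylbut-2-en-1-yl)stannane (2.5 equiv), Pd(PPh3)4 (10 mol%), DMF, 100 °C
Reagents that add atoms: tributyl(3-methylbut-2-en-1-yl)stannane, CCCC[Sn](CCCC)(CCCC)CC=C(C)C
Why: Twofold Stille coupling; the allylic stannane transfers its less substituted carbon, so the linear 3-methylbut-2-enyl groups should result, and the ester is tolerated.

**Step 12**
Reactants: 15 methyl 4-methoxy-3,5-bis(3-methylbut-2-en-1-yl)benzoate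
Product: 16 4-methoxy-3,5-bis(3-methylbut-2-en-1-yl)benzoic acid
Conditions: LiOH, THF/MeOH/H2O, 50 °C; then 1 M HCl, 0 °C
Reagents that add atoms: lithium hydroxide, [Li+].[OH-]
Why: Saponification of the unhindered methyl ester; a cold, dilute acid work-up should leave the trisubstituted alkenes intact.

**Step 13**
Reactants: 12 (1R)-4-methyl-1-(propan-2-yl)cyclohex-3-en-1-ol and 16 4-methoxy-3,5-bis(3-methylbut-2-en-1-yl)benzoic acid
Product: 19 (1R)-4-methyl-1-(propan-2-yl)cyclohex-3-en-1-yl 4-methoxy-3,5-bis(3-methylbut-2-en-1-yl)benzoate, via acid chloride 17 (not isolated), via lithium alkoxide 18 (not isolated)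
Conditions: 16, 1-chloro-N,N,2-trimethylprop-1-en-1-amine, CH2Cl2, 0 °C to rt; 12, n-BuLi, THF, −78 °C to 0 °C; combine, 0 °C to rt
Reagents that add atoms: none
Why: The acid chloride is made under neutral conditions with an α-chloroenamine (no HCl that could add to the prenyl alkenes) and acylates the pre-formed lithium alkoxide of the hindered tertiary alcohol (nucleophilic acyl substitution); the C–O bond at the stereocentre is never broken, so the configuration is retained.

**Compound list**
1 | 3-(benzyloxy)cyclobutan-1-one | O=C1CC(OCc2ccccc2)C1 | starting material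
2 | 3-(benzyloxy)-1-(propan-2-yl)cyclobutan-1-ol (cis/trans mixture) | CC(C)C1(O)CC(OCc2ccccc2)C1 | intermediate
3 | {[3-(benzyloxy)-1-(propan-2-yl)cyclobutyl]oxy}triethylsilane (cis/trans mixture) | CC[Si](CC)(CC)OC1(C(C)C)CC(OCc2ccccc2)C1 | intermediate
4 | 3-(propan-2-yl)-3-[(triethylsilyl)oxy]cyclobutan-1-ol (cis/trans mixture) | CC[Si](CC)(CC)OC1(C(C)C)CC(O)C1 | intermediate
5 | 3-(propan-2-yl)-3-[(triethylsilyl)oxy]cyclobutan-1-one | CC[Si](CC)(CC)OC1(C(C)C)CC(=O)C1 | intermediate
6 | prop-1-yn-1-ylmagnesium bromide | CC#C[Mg]Br | starting material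
7 | triethoxy(prop-1-yn-1-yl)silane | CC#C[Si](OCC)(OCC)OCC | intermediate
8 | (5S)-2-methyl-5-(propan-2-yl)-3-(triethoxysilyl)-5-[(triethylsilyl)oxy]cyclohex-2-en-1-one | CC[Si](CC)(CC)O[C@@]1(C(C)C)CC(=O)C(C)=C([Si](OCC)(OCC)OCC)C1 | intermediate
9 | (5R)-2-methyl-5-(propan-2-yl)-5-[(triethylsilyl)oxy]cyclohex-2-en-1-one | CC[Si](CC)(CC)O[C@@]1(C(C)C)CC(=O)C(C)=CC1 | intermediate
10 | 4-methyl-N'-{(5R)-2-methyl-5-(propan-2-yl)-5-[(triethylsilyl)oxy]cyclohex-2-en-1-ylidene}benzenesulfonohydrazide (tosylhydrazone) | CC[Si](CC)(CC)O[C@@]1(C(C)C)CC(=NNS(=O)(=O)c2ccc(C)cc2)C(C)=CC1 | intermediate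
11 | triethyl{[(1R)-4-methyl-1-(propan-2-yl)cyclohex-3-en-1-yl]oxy}silane | CC[Si](CC)(CC)O[C@@]1(C(C)C)CC=C(C)CC1 | intermediate
12 | (1R)-4-methyl-1-(propan-2-yl)cyclohex-3-en-1-ol, (R)-terpinen-4-ol | O[C@@]1(C(C)C)CC=C(C)CC1 | intermediate
13 | methyl 3,5-dibromo-4-hydroxybenzoate | COC(=O)c1cc(Br)c(O)c(Br)c1 | starting material
14 | methyl 3,5-dibromo-4-methoxybenzoate | COC(=O)c1cc(Br)c(OC)c(Br)c1 | intermediate
15 | methyl 4-methoxy-3,5-bis(3-methylbut-2-en-1-yl)benzoate | COC(=O)c1cc(CC=C(C)C)c(OC)c(CC=C(C)C)c1 | intermediate
16 | 4-methoxy-3,5-bis(3-methylbut-2-en-1-yl)benzoic acid | OC(=O)c1cc(CC=C(C)C)c(OC)c(CC=C(C)C)c1 | intermediate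
17 | 4-methoxy-3,5-bis(3-methylbut-2-en-1-yl)benzoyl chloride (acid chloride) | ClC(=O)c1cc(CC=C(C)C)c(OC)c(CC=C(C)C)c1 | intermediate
18 | lithium (1R)-4-methyl-1-(propan-2-yl)cyclohex-3-en-1-olate (lithium alkoxide) | [Li]O[C@@]1(C(C)C)CC=C(C)CC1 | intermediate
19 | (1R)-4-methyl-1-(propan-2-yl)cyclohex-3-en-1-yl 4-methoxy-3,5-bis(3-methylbut-2-en-1-yl)benzoate | COc1c(CC=C(C)C)cc(C(=O)O[C@@]2(C(C)C)CC=C(C)CC2)cc1CC=C(C)C | target

**Count**
Total steps: 13. Longest linear sequence: 9 steps (steps 1, 2, 3, 4, 6, 7, 8, 9, 13).

**Steps most likely to fail**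

Step 6 (proposed new method). The chiral ligand may discriminate poorly between the two enantiotopic ring bonds in the β-carbon elimination, the alkyne may insert with partly reversed orientation, or the alkylnickel intermediate may lose the siloxy group by β-elimination. Fallback, setting out from 5 and 7 and coming back at 9: the annulation is run without asymmetric induction under the established Ni(cod)2/PCy3 conditions (toluene, 100 °C) to give the racemic silyl enone F1. AgF protodesilylation as in step 7 then gives the racemic enone F2, and preparative chromatography on a chiral stationary phase (supercritical CO2/2-propanol) separates the enantiomers; the (5R)-enantiomer is 9. Stereocontrol thus rests on resolution instead of catalyst control.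

Step 7. Silicon-to-silver exchange may be sluggish at the tetrasubstituted, electron-poor alkenylsilane, or the ketone may enolise with loss of the β-siloxy group and aromatisation to a phenol. Fallback, setting out from 8 and coming back at 12: the ketone is first removed as a source of enolisation by Luche reduction (NaBH4, CeCl3·7H2O, EtOH, −40 °C) to the allylic alcohol F3. Basic fluoride is then harmless, and Bu4NF in THF at 50 °C takes off both the carbon-bound and the oxygen-bound silicon to give the diol F4. Mitsunobu displacement of the secondary allylic hydroxyl with 2-nitrobenzenesulfonylhydrazide (PPh3, diethyl azodicarboxylate, THF, −30 °C to rt) gives an allylic diazene that loses N2 by retro-ene shift with the same 1,3-transposition as step 8, delivering 12 directly.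

Step 8. The sulfonylhydrazide may add in conjugate fashion instead of condensing, hydride may be delivered 1,4 instead of 1,2, or siloxide may be eliminated; any pathway through an allylic ion or radical would move the double bond and so erode the enantiopurity. Fallback, setting out from 9 and coming back at 11: conjugate reduction with LiBH(s-Bu)3 (THF, −78 °C) gives the regiodefined lithium enolate, which is trapped with PhNTf2 as the enol triflate F5. Palladium-catalysed formate reduction (Pd(OAc)2, PPh3, Bu3N, HCO2H, DMF, 60 °C) replaces the C–O bond by C–H without moving the double bond and gives 11.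

**Further compounds**
F1 | step 6 | racemic 2-methyl-5-(propan-2-yl)-3-(triethoxysilyl)-5-[(triethylsilyl)oxy]cyclohex-2-en-1-one | CC[Si](CC)(CC)OC1(C(C)C)CC(=O)C(C)=C([Si](OCC)(OCC)OCC)C1
F2 | step 6 | racemic 2-methyl-5-(propan-2-yl)-5-[(triethylsilyl)oxy]cyclohex-2-en-1-one | CC[Si](CC)(CC)OC1(C(C)C)CC(=O)C(C)=CC1
F3 | step 7 | (5S)-2-methyl-5-(propan-2-yl)-3-(triethoxysilyl)-5-[(triethylsilyl)oxy]cyclohex-2-en-1-ol (both C1 epimers) | CC[Si](CC)(CC)O[C@@]1(C(C)C)CC(O)C(C)=C([Si](OCC)(OCC)OCC)C1
F4 | step 7 | (5R)-2-methyl-5-(propan-2-yl)cyclohex-2-ene-1,5-diol (both C1 epimers) | O[C@@]1(C(C)C)CC(O)C(C)=CC1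
F5 | step 8 | (5R)-2-methyl-5-(propan-2-yl)-5-[(triethylsilyl)oxy]cyclohex-1-en-1-yl trifluoromethanesulfonate | CC[Si](CC)(CC)O[C@@]1(C(C)C)CC(OS(=O)(=O)C(F)(F)F)=C(C)CC1
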